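**Retrosynthetic overview**
1. Target 20 ⇐ O-demethylation of methyl ether 18 ⇐ dibromination of phenol 17 ortho and para to its free OH.
2. 17 ⇐ dehydrogenative aromatisation of 2-aryloxycyclohexenone 15. Ring A is built on the oxygen of a finished ring B, so the two bromination levels never compete.
3. 15 ⇐ intramolecular aldol condensation and decarboxylation of the adduct from the intermolecular Michael addition of β-keto ester 9 to acrolein (key C–C bond).
4. 9 ⇐ crossed Claisen condensation of tert-butyl acetate enolate with aryloxyacetate 5 ⇐ Williamson etherification of tetrabromoguaiacol 3 ⇐ perbromination of guaiacol.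
5. Ring order: ring B is bought as guaiacol and perbrominated first; ring A is then made de novo (Claisen, Michael, aldol, aromatisation).

Assumption: the target has no stereocentre and its diaryl ether axis rotates freely, so it is one achiral compound and no stereocontrol is needed. Compounds 11, 12, 14 and 16 are racemic and lose their stereocentres on the way.

Abbreviation: "aryloxy" = 2,3,4,5-tetrabromo-6-methoxyphenoxy.

**Step 1**
Reactants: 1 guaiacol (2-methoxyphenol); 2 bromine
Product: 3 3,4,5,6-tetrabromo-2-methoxyphenol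
Conditions: Br2 (6 equiv), Fe powder (5 mol %), CHCl3, 0 °C → reflux; aq. NaHSO3
Reagents that add atoms: bromine, BrBr
Why: Electrophilic aromatic bromination; OH and OMe activate all four positions, three bromines enter readily and FeBr3 forces the last one into the flanked C3 position, while bisulfite returns any bromodienone to the phenol.

**Step 2**
Reactants: 3 3,4,5,6-tetrabromo-2-methoxyphenol; 4 methyl bromoacetate
Product: 5 methyl 2-(2,3,4,5-tetrabromo-6-methoxyphenoxy)acetate
Conditions: K2CO3 (1.5 equiv), DMF, 50 °C
Reagents that add atoms: methyl bromoacetate, COC(=O)CBr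
Why: Williamson ether synthesis (SN2); the acidic polybromophenol is fully deprotonated by carbonate and the unhindered α-bromo ester is reactive enough for the flanked phenoxide.

**Step 3**
Reactants: 5 methyl 2-(2,3,4,5-tetrabromo-6-methoxyphenoxy)acetate; 6 tert-butyl acetate (2.3 equiv)
Product: 9 tert-butyl 3-oxo-4-(2,3,4,5-tetrabromo-6-methoxyphenoxy)butanoate, via lithium enolate of tert-butyl acetate 7 (not isolated), via lithium enolate of the keto ester 8 (not isolated)
Conditions: LDA (2.3 equiv, commercial solution), THF, −78 °C; then 5, −78 → −40 °C; 1 M HCl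
Reagents that add atoms: tert-butyl acetate, CC(=O)OC(C)(C)C
Why: Crossed Claisen condensation; the tert-butyl acetate enolate adds to the more electrophilic α-aryloxy methyl ester, and the second equivalent deprotonates the β-keto ester as it forms, which drives the C–C bond formation (ring B has no C–H for LDA to metalate).

**Step 4**
Reactants: 9 tert-butyl 3-oxo-4-(2,3,4,5-tetrabromo-6-methoxyphenoxy)butanoate; 10 acrolein
Product: 11 tert-butyl 5-oxo-2-[2-(2,3,4,5-tetrabromo-6-methoxyphenoxy)acetyl]pentanoate (racemic)
Conditions: acrolein (1.1 equiv, slow addition), Et3N (10 mol %), CH2Cl2, −20 → 0 °C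
Reagents that add atoms: acrolein, C=CC=O
Why: Intermolecular Michael addition; under amine catalysis only the doubly activated C2–H is enolised and this soft enolate adds 1,4 to acrolein, completing the six-carbon chain of ring A (the new stereocentre is racemic and is erased in step 5).

**Step 5**
Reactants: 11 tert-butyl 5-oxo-2-[2-(2,3,4,5-tetrabromo-6-methoxyphenoxy)acetyl]pentanoate
Product: 15 2-(2,3,4,5-tetrabromo-6-methoxyphenoxy)cyclohex-2-en-1-one, via keto acid 12 (not isolated), via keto aldehyde 13 (not isolated), via aldol 14 (not isolated)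
Conditions: TsOH·H2O (0.3 equiv), toluene, 80 °C
Reagents that add atoms: none
Why: Acid cleaves the tert-butyl ester, the β-keto acid decarboxylates, and the ketone enolises toward the aryloxy-bearing carbon for an intramolecular aldol condensation whose only feasible ring size is six (Robinson-type annulation; all stereocentres vanish on dehydration).

**Step 6**
Reactants: 15 2-(2,3,4,5-tetrabromo-6-methoxyphenoxy)cyclohex-2-en-1-one
Product: 17 2-(2,3,4,5-tetrabromo-6-methoxyphenoxy)phenol, via 6-bromo enone 16 (not isolated)
Conditions: CuBr2 (2.2 equiv), LiBr (1 equiv), MeCN, reflux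
Reagents that add atoms: none
Why: Dehydrogenative aromatisation; α'-bromination by CuBr2 and loss of HBr give the keto tautomer of a phenol, which aromatises irreversibly, and any stray bromine para to the new OH is the one wanted in step 7.

**Step 7**
Reactants: 17 2-(2,3,4,5-tetrabromo-6-methoxyphenoxy)phenol; 2 bromine
Product: 18 2,4-dibromo-6-(2,3,4,5-tetrabromo-6-methoxyphenoxy)phenol
Conditions: Br2 (2.05 equiv), AcOH–CH2Cl2, 0 °C → rt; aq. Na2S2O3
Reagents that add atoms: bromine, BrBr
Why: Electrophilic aromatic bromination; the free OH is the strongest director on ring A (the aryloxy oxygen is a weak donor because its aryl group is electron-poor), so bromine enters para and ortho to OH, and ring B has no C–H left.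

**Step 8**
Reactants: 18 2,4-dibromo-6-(2,3,4,5-tetrabromo-6-methoxyphenoxy)phenol
Product: 20 3,4,5,6-tetrabromo-2-(3,5-dibromo-2-hydroxyphenoxy)phenol, via bis(dibromoboryl) ether 19 (not isolated)
Conditions: BBr3 (4 equiv), CH2Cl2, −78 °C → rt; then H2O, 0 °C
Reagents that add atoms: none
Why: Lewis-acid cleavage of the aryl methyl ether; BBr3 coordinates the methoxy oxygen and bromide attacks the methyl group (SN2), the diaryl ether and aryl bromides are inert, and water hydrolyses the aryl borates to the two phenols.

**Compound list**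
1 | guaiacol (2-methoxyphenol) | COc1ccccc1O | starting material
2 | bromine | BrBr | starting material
3 | 3,4,5,6-tetrabromo-2-methoxyphenol | COc1c(O)c(Br)c(Br)c(Br)c1Br | intermediate
4 | methyl bromoacetate | COC(=O)CBr | starting material
5 | methyl 2-(2,3,4,5-tetrabromo-6-methoxyphenoxy)acetate | COC(=O)COc1c(OC)c(Br)c(Br)c(Br)c1Br | intermediate
6 | tert-butyl acetate | CC(=O)OC(C)(C)C | starting material
7 | lithium enolate of tert-butyl acetate (not isolated) | [Li]OC(=C)OC(C)(C)C | intermediate
8 | lithium enolate of tert-butyl 3-oxo-4-(aryloxy)butanoate (not isolated) | COc1c(OCC(O[Li])=CC(=O)OC(C)(C)C)c(Br)c(Br)c(Br)c1Br | intermediate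
9 | tert-butyl 3-oxo-4-(2,3,4,5-tetrabromo-6-methoxyphenoxy)butanoate | COc1c(OCC(=O)CC(=O)OC(C)(C)C)c(Br)c(Br)c(Br)c1Br | intermediate
10 | acrolein (prop-2-enal) | C=CC=O | starting material
11 | tert-butyl 5-oxo-2-[2-(2,3,4,5-tetrabromo-6-methoxyphenoxy)acetyl]pentanoate (racemic) | COc1c(OCC(=O)C(CCC=O)C(=O)OC(C)(C)C)c(Br)c(Br)c(Br)c1Br | intermediate
12 | 5-oxo-2-[2-(2,3,4,5-tetrabromo-6-methoxyphenoxy)acetyl]pentanoic acid (racemic, not isolated) | COc1c(OCC(=O)C(CCC=O)C(O)=O)c(Br)c(Br)c(Br)c1Br | intermediate
13 | 5-oxo-6-(2,3,4,5-tetrabromo-6-methoxyphenoxy)hexanal (not isolated) | COc1c(OCC(=O)CCCC=O)c(Br)c(Br)c(Br)c1Br | intermediate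
14 | 3-hydroxy-2-(2,3,4,5-tetrabromo-6-methoxyphenoxy)cyclohexan-1-one (racemic diastereomer mixture, not isolated) | COc1c(OC2C(O)CCCC2=O)c(Br)c(Br)c(Br)c1Br | intermediate
15 | 2-(2,3,4,5-tetrabromo-6-methoxyphenoxy)cyclohex-2-en-1-one | COc1c(OC2=CCCCC2=O)c(Br)c(Br)c(Br)c1Br | intermediate
16 | 6-bromo-2-(2,3,4,5-tetrabromo-6-methoxyphenoxy)cyclohex-2-en-1-one (racemic, not isolated) | COc1c(OC2=CCCC(Br)C2=O)c(Br)c(Br)c(Br)c1Br | intermediate
17 | 2-(2,3,4,5-tetrabromo-6-methoxyphenoxy)phenol | COc1c(Oc2ccccc2O)c(Br)c(Br)c(Br)c1Br | intermediate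
18 | 2,4-dibromo-6-(2,3,4,5-tetrabromo-6-methoxyphenoxy)phenol | COc1c(Oc2cc(Br)cc(Br)c2O)c(Br)c(Br)c(Br)c1Br | intermediate
19 | bis(dibromoboryl) ether of 20 (not isolated) | BrB(Br)Oc1c(Br)cc(Br)cc1Oc1c(OB(Br)Br)c(Br)c(Br)c(Br)c1Br | intermediate
20 | 3,4,5,6-tetrabromo-2-(3,5-dibromo-2-hydroxyphenoxy)phenol | Oc1c(Br)cc(Br)cc1Oc1c(O)c(Br)c(Br)c(Br)c1Br | target

**Totals**
Total step count: 8. Longest linear sequence: 8 steps (1 → 20).

**Three steps most likely to fail**

Step 1. The fourth bromine must enter a flanked position under Lewis-acid conditions that can also cleave the methyl ether. The fallback sets out from 1 and comes back at 3. Guaiacol 1 is deliberately demethylated (48% HBr, AcOH, reflux) to catechol F1, which is also a cheap commercial chemical. Catechol is perbrominated with bromine 2 in AcOH, without catalyst, to 3,4,5,6-tetrabromobenzene-1,2-diol F2. One of its two equivalent hydroxyls is then methylated (MeI 1.0 equiv, Li2CO3, DMF, 40 °C; the monoanion forms selectively because the first pKa is far below the second). Unreacted diol and neutral dimethyl ether are removed by pH-controlled extraction, giving 3.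

Step 4. Acrolein polymerises easily and the mono-adduct can add a second acrolein. The fallback sets out from 9 and comes back at 11, replacing the conjugate addition by an alkylation with a masked aldehyde. Keto ester 9 is C-alkylated with 2-(2-bromoethyl)-1,3-dioxolane (K2CO3, NaI cat., DMF, 50 °C) to tert-butyl 4-(1,3-dioxolan-2-yl)-2-[2-(2,3,4,5-tetrabromo-6-methoxyphenoxy)acetyl]butanoate F3. PPTS in wet acetone at 50 °C then unmasks the aldehyde and gives 11 without touching the tert-butyl ester.

Step 5. The acid-mediated cascade may stall at a lactol or 4H-pyran, or the aldol closure may be low-yielding. The fallback sets out from 3 and comes back at 15, bringing in all six ring-A carbons as a preformed ring. Phenol 3 is O-alkylated with 2-chlorocyclohexanone (K2CO3, KI, DMF, 60 °C) to 2-(2,3,4,5-tetrabromo-6-methoxyphenoxy)cyclohexan-1-one F4. Dehydrogenation with IBX (DMSO, 70 °C) gives enone 15 together with its isomer 6-(2,3,4,5-tetrabromo-6-methoxyphenoxy)cyclohex-2-en-1-one F5. The two need not be separated, because step 6 converts both into phenol 17.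

**Further compounds**
F1 | step 1 | catechol (benzene-1,2-diol) | Oc1ccccc1O
F2 | step 1 | 3,4,5,6-tetrabromobenzene-1,2-diol | Oc1c(O)c(Br)c(Br)c(Br)c1Br
F3 | step 4 | tert-butyl 4-(1,3-dioxolan-2-yl)-2-[2-(2,3,4,5-tetrabromo-6-methoxyphenoxy)acetyl]butanoate (racemic) | COc1c(OCC(=O)C(CCC2OCCO2)C(=O)OC(C)(C)C)c(Br)c(Br)c(Br)c1Br
F4 | step 5 | 2-(2,3,4,5-tetrabromo-6-methoxyphenoxy)cyclohexan-1-one (racemic) | COc1c(OC2CCCCC2=O)c(Br)c(Br)c(Br)c1Br
F5 | step 5 | 6-(2,3,4,5-tetrabromo-6-methoxyphenoxy)cyclohex-2-en-1-one (racemic) | COc1c(OC2CCC=CC2=O)c(Br)c(Br)c(Br)c1Br
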